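**Two times.** This flask is to be read at 8.0 min and at 25 h; the earlier time lies before the first reading of either run, at 1.00 h in the south-east run.

| flask | J | remark | time |
|---|---|---|---|
| south-east | 0.020 M | the very flask that is asked about, followed so far |  |
| north-east | 0.013 M | run made earlier |  |
| flask | 0.020 M |  | 25 h |

| run | time / h | E / % | L / % |
|---|---|---|---|
| south-east | 1.00 | 7.0 | 11.1 |
| south-east | 1.50 | 8.6 | 15.6 |
| south-east | 3.00 | 13.6 | 24.7 |
| south-east | 5.00 | 16.1 | 29.9 |
| south-east | 8.00 | 18.0 | 32.9 |
| south-east | 12.0 | 18.1 | 35.0 |
| north-east | 2.00 | 10.8 | 19.9 |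
| north-east | 3.00 | 13.6 | 25.0 |
| north-east | 6.00 | 16.8 | 31.3 |
| north-east | 10.0 | 18.4 | 33.4 |
| north-east | 15.0 | 19.1 | 34.1 |
| north-east | 25.0 | 18.8 | 35.2 |

(each reading ± 0.5 percentage points)

- what was read earlier has a scatter of 0.5 percentage points, one standard deviation
- a reading or a percentage of E counts all its forms, free or not

* share of E in E plus L at 8.0 min
* share of E in E plus L at 25 h

**End first.** At its last reading the north-east run holds a share of E in E plus L of 34.8 %, and we commit to that for 25 h. Both runs read 13.6 % of E at 3.00 h despite their different charges, so we treat the percentages as independent of the charge. The south-east total at that time, set against the last north-east total, gives E plus L a time constant of 2.43 h.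

**A lag.** But at 1.00 h the south-east share is 38.7 %, higher than the end share. So we suppose that L is E's curve, scaled to the end ratio and passed through a first-order lag. At that reading L falls short of the scaled curve by 1.1 percentage points in E's units. Divided by E's slope there, this gives 0.209 h, and that lag puts the share at 8.0 min at 67.2 %.

**Link reforged.** That rests on one shortfall against a scatter of 0.5 points. We pool the shortfalls and slopes of the earliest readings, at 1.00 h, 1.50 h and 2.00 h. This gives the lag of L, the time by which L trails E's scaled curve (its induction period), as 0.119 h. The early time is a little longer than this lag, and we commit to a share of 57.3 %, lower than the first figure.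

**The result.** The forecast gave 35.5 % and 35 %, noting that “nothing has been measured that early”. The flask gives 62.3 % at 8.0 min and 35.0 % at 25 h.

    J → D (k = 0.0572 h⁻¹)
    J + E ⇌ X, settled at all times (K = 27.6 L mol⁻¹)
    G ⇌ Q (K = 1.70, k = 0.0707 h⁻¹)
    J ⇌ G (K = 0.854, k = 4.36 h⁻¹)
    G → D (k = 0.0318 h⁻¹)
    J → E (k = 0.144 h⁻¹)
    G → L (k = 0.360 h⁻¹)
    G → Z (k = 0.330 h⁻¹)

**The neighbour.** J goes straight to E but reaches L through G. In this flask our 57.3 % stands 5.0 points below the result. A neighbouring flask holds 0.012 M of J, with the time and all else kept. The same lag of 0.119 h gives it the same 57.3 % at 8.0 min, and the end share gives it 34.8 % at 25 h. That neighbouring flask gives 62.3 % at 8.0 min and 35.0 % at 25 h.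

All runs were computed on assumed constants; scatter was added.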